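**Assumptions**
- The target, (6,7-dimethoxy-1H-isochromen-3-yl)(2,4-dimethoxyphenyl)methanone, has no stereocentre and its only C=C is endocyclic, so it is achiral and there is no enantiomer to select.
- The route has only two steps, so the closing risk ranking covers both of them rather than three.

**Retrosynthetic overview**
1. Target 7 ⇒ break C1–C8a (Friedel–Crafts closure of an O–CH2+ oxocarbenium ion onto the veratryl ring, the closure presumed in peltogynoid-type biogenesis, where an oxidised O-methyl carbon bridges to ring B) and C3=C4 (loss of HCl) ⇒ acyclic β-chloro α-(methoxymethoxy) ketone 5.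
2. 5 ⇒ trans-chalcone epoxide 4 + MOMCl (oxirane cleavage, same flask as line 1).
3. 4 ⇒ Darzens condensation of phenacyl bromide 1 with veratraldehyde 2.
4. Ring order: both benzene rings are bought; the pyran ring is the only ring made, and it is made last.

**Route**

Step 1
Reactants: 1 2-bromo-1-(2,4-dimethoxyphenyl)ethan-1-one; 2 3,4-dimethoxybenzaldehyde
Product: 4 rac-trans-(2,4-dimethoxyphenyl)[3-(3,4-dimethoxyphenyl)oxiran-2-yl]methanone, via bromohydrin aldolate 3 (not isolated)
Conditions: NaOH (1.2 equiv, 2 M aq.), EtOH, 0 °C → rt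
Reagents that add atoms: none
Why: Darzens condensation: the bromo-enolate of 1 adds reversibly to aldehyde 2 and the aldolate closes by intramolecular SN2 displacement of bromide, giving mainly the trans epoxide as a racemate; both new stereocentres are erased in step 2, so neither dr nor ee matters.

Step 2
Reactants: 4 rac-trans-(2,4-dimethoxyphenyl)[3-(3,4-dimethoxyphenyl)oxiran-2-yl]methanone
Product: 7 (6,7-dimethoxy-1H-isochromen-3-yl)(2,4-dimethoxyphenyl)methanone, via chloro MOM ether 5 (not isolated), via 4-chloroisochroman 6 (not isolated)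
Conditions: MOMCl (1.2 equiv), ZnCl2 (10 mol%, 1 M in Et2O, added last), CH2Cl2 (0.05 M), −20 → 0 °C; then TfOH (20 mol%), 0 °C → rt; aq. NaHCO3 work-up
Reagents that add atoms: chloromethyl methyl ether (MOMCl), COCCl
Why: Proposed new method: ZnCl2-catalysed cleavage of the oxirane by the α-chloro ether (known for epoxides with acyl chlorides and chloromethyl ethers) puts chloride on the veratryl-stabilised benzylic carbon and CH2OMe on the α-oxygen (5); TfOH then ionises this mixed formaldehyde acetal to the O=CH2+ oxocarbenium ion, which closes in a six-membered Friedel–Crafts (oxa-Pictet–Spengler) mode para to the 3-OMe group of the veratryl ring (6), and the 4-chloride (benzylic, para to OMe, β to the ketone) leaves as HCl by E1/E1cB to give the conjugated enol ether; the closest known reaction type is the acid-mediated cyclisation of MOM/MEM ethers of 2-arylethanols to isochromans; no stereocentre remains.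

**Compound list**
1 | 2-bromo-1-(2,4-dimethoxyphenyl)ethan-1-one | COc1ccc(C(=O)CBr)c(OC)c1 | starting material
2 | 3,4-dimethoxybenzaldehyde (veratraldehyde) | COc1ccc(C=O)cc1OC | starting material
3 | 2-bromo-1-(2,4-dimethoxyphenyl)-3-(3,4-dimethoxyphenyl)-3-hydroxypropan-1-one (as its alkoxide; racemic, diastereomers equilibrating by retro-aldol, configuration not fixed) | COc1ccc(C(=O)C(Br)C(O)c2ccc(OC)c(OC)c2)c(OC)c1 | intermediate
4 | rac-trans-(2,4-dimethoxyphenyl)[3-(3,4-dimethoxyphenyl)oxiran-2-yl]methanone ((2R*,3S*); one enantiomer drawn) | COc1ccc(C(=O)[C@@H]2O[C@H]2c2ccc(OC)c(OC)c2)c(OC)c1 | intermediate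
5 | 3-chloro-1-(2,4-dimethoxyphenyl)-3-(3,4-dimethoxyphenyl)-2-(methoxymethoxy)propan-1-one (racemic diastereomer mixture, configuration irrelevant) | COCOC(C(Cl)c1ccc(OC)c(OC)c1)C(=O)c1ccc(OC)cc1OC | intermediate
6 | (4-chloro-6,7-dimethoxy-3,4-dihydro-1H-isochromen-3-yl)(2,4-dimethoxyphenyl)methanone (racemic diastereomer mixture, configuration irrelevant) | COc1ccc(C(=O)C2OCc3cc(OC)c(OC)cc3C2Cl)c(OC)c1 | intermediate
7 | (6,7-dimethoxy-1H-isochromen-3-yl)(2,4-dimethoxyphenyl)methanone (achiral) | COc1ccc(C(=O)C2=Cc3cc(OC)c(OC)cc3CO2)c(OC)c1 | target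

**Totals**
Total step count: 2. Longest linear sequence: 2.

**Steps most likely to fail**

Most likely: step 2. The risks are a Lewis-acid (Meinwald) 1,2-aroyl shift of 4 to the β-keto aldehyde before MOMCl captures the epoxide, intermolecular methoxymethylation at C5 of the 2,4-dimethoxybenzoyl ring by free MOMCl, and slow closure of the oxocarbenium ion. The fallback sets out from 4 and comes back at 7. It installs the C=C bond first and never generates a benzylic cation next to the acyl group under Lewis acid. Epoxide 4 is opened with anhydrous HCl (4 M in dioxane, 0 °C) to the chlorohydrin 3-chloro-1-(2,4-dimethoxyphenyl)-3-(3,4-dimethoxyphenyl)-2-hydroxypropan-1-one F1. Warming with NaOAc in EtOH removes HCl and gives the diosphenol (Z)-1-(2,4-dimethoxyphenyl)-3-(3,4-dimethoxyphenyl)-2-hydroxyprop-2-en-1-one F2, the enol of the 1,2-dione. O-Alkylation with MOMCl/iPr2NEt in CH2Cl2 gives the enol ether (Z)-1-(2,4-dimethoxyphenyl)-3-(3,4-dimethoxyphenyl)-2-(methoxymethoxy)prop-2-en-1-one F3, in which the enol oxygen and the veratryl ring are cis. Catalytic TfOH in dilute CH2Cl2 (−20 °C → rt) then ionises the isolated acetal and closes the ring directly to 7 with loss of methanol.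

Second: step 1. The risks are slow aldol addition to the electron-rich aldehyde, solvolysis of the bromide by hydroxide/ethanol, and self-condensation of 1. The fallback sets out from 2 and comes back at 4. Commercial 1-(2,4-dimethoxyphenyl)ethan-1-one F4 is condensed with 2 (KOH, EtOH, rt; Claisen–Schmidt) to the chalcone (E)-1-(2,4-dimethoxyphenyl)-3-(3,4-dimethoxyphenyl)prop-2-en-1-one F5. This is epoxidised with 30% H2O2/NaOH in MeOH–THF (Weitz–Scheffer nucleophilic epoxidation) to give 4.

There is no third step to rank.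

**Further compounds**
F1 | step 2 | 3-chloro-1-(2,4-dimethoxyphenyl)-3-(3,4-dimethoxyphenyl)-2-hydroxypropan-1-one (racemic diastereomer mixture) | COc1ccc(C(=O)C(O)C(Cl)c2ccc(OC)c(OC)c2)c(OC)c1
F2 | step 2 | (Z)-1-(2,4-dimethoxyphenyl)-3-(3,4-dimethoxyphenyl)-2-hydroxyprop-2-en-1-one | COc1ccc(C(=O)/C(O)=C/c2ccc(OC)c(OC)c2)c(OC)c1
F3 | step 2 | (Z)-1-(2,4-dimethoxyphenyl)-3-(3,4-dimethoxyphenyl)-2-(methoxymethoxy)prop-2-en-1-one | COc1ccc(C(=O)/C(OCOC)=C/c2ccc(OC)c(OC)c2)c(OC)c1
F4 | step 1 | 1-(2,4-dimethoxyphenyl)ethan-1-one (bought, not made) | CC(=O)c1ccc(OC)cc1OC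
F5 | step 1 | (E)-1-(2,4-dimethoxyphenyl)-3-(3,4-dimethoxyphenyl)prop-2-en-1-one | COc1ccc(C(=O)/C=C/c2ccc(OC)c(OC)c2)c(OC)c1
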